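**Retrosynthetic overview**
1. Target 11 comes from its tetra-TIPS ether 10 by one global desilylation.
2. Key step: both aryl–CH2CH2 bonds of 10 are cut at once, a two-directional double B-alkyl Suzuki coupling of dibromo-diarylmethane 6 with alkylborane 9 (from protected 4-vinylguaiacol 8).
3. The central Ar–CH2–Ar unit (6) comes from carbinol 5, built from two ortho-lithiated aryl bromides 3 and ethyl formate as the one-carbon linchpin. Deprotonation between Br and OMe fixes the bridge position, so the biomimetic gigantol + CH2O condensation and its regiochemistry problem are avoided.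
4. No ring is formed: all four benzene rings are bought (2 × 3-bromo-5-methoxyphenol, 2 × 4-vinylguaiacol).

Assumption: the target has no stereocentre and is achiral, so "single enantiomer" means the compound itself and no stereocontrol is needed.

**Route**

Step 1
Reactants: 1 3-bromo-5-methoxyphenol
Product: 2 (3-bromo-5-methoxyphenoxy)triisopropylsilane
Conditions: TIPSCl (1.2 equiv), imidazole (2.5 equiv), DMF, rt
Reagents that add atoms: triisopropylsilyl chloride, CC(C)[Si](Cl)(C(C)C)C(C)C
Why: Standard phenol O-silylation; the bulky TIPS group later shields both of its ortho positions from metalation and survives base, mild acid and Pd coupling.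

Step 2
Reactants: 2 (3-bromo-5-methoxyphenoxy)triisopropylsilane (2 equiv)
Product: 5 bis[2-bromo-6-methoxy-4-(triisopropylsilyloxy)phenyl]methanol, via [2-bromo-6-methoxy-4-(triisopropylsilyloxy)phenyl]lithium 3 (not isolated), via 2-bromo-6-methoxy-4-(triisopropylsilyloxy)benzaldehyde 4 (not isolated)
Conditions: commercial LDA solution (0.98 equiv per 2), THF, −78 °C, 1 h; HCO2Et (0.48 equiv), −78 → −40 °C; H2O quench
Reagents that add atoms: ethyl formate, CCOC=O (gives the CH–OH carbon and oxygen of 4 and 5); lithium diisopropylamide, CC(C)N([Li])C(C)C (gives the Li of 3 only)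
Why: Directed ortho-metalation removes the most acidic ring proton, the one flanked by Br and OMe, and two aryllithiums then add to the formate ester (ester → aldehyde 4 → carbinol), with −78 °C keeping the ortho-bromoaryllithium from losing LiBr to an aryne.

Step 3
Reactants: 5 bis[2-bromo-6-methoxy-4-(triisopropylsilyloxy)phenyl]methanol
Product: 6 bis[2-bromo-6-methoxy-4-(triisopropylsilyloxy)phenyl]methane
Conditions: Et3SiH (3 equiv), TFA (10 equiv), CH2Cl2, 0 °C, 30 min
Reagents that add atoms: none
Why: Ionic hydrogenation: the benzhydrol ionises easily to a cation stabilised by para-OSi and ortho-OMe donors on both rings and is trapped by silane hydride, while aryl bromides and aryl TIPS ethers are inert to these conditions.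

Step 4
Reactants: 7 2-methoxy-4-vinylphenol (4-vinylguaiacol)
Product: 8 triisopropyl(2-methoxy-4-vinylphenoxy)silane
Conditions: TIPSCl (1.2 equiv), imidazole (2.5 equiv), DMF, 0 °C → rt (trace BHT)
Reagents that add atoms: triisopropylsilyl chloride, CC(C)[Si](Cl)(C(C)C)C(C)C
Why: Standard phenol O-silylation; it masks the acidic OH before hydroboration and uses the same protecting group as the core, so one final reagent removes all four.

Step 5
Reactants: 6 bis[2-bromo-6-methoxy-4-(triisopropylsilyloxy)phenyl]methane; 8 triisopropyl(2-methoxy-4-vinylphenoxy)silane (2.6 equiv)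
Product: 10 bis{2-methoxy-6-[2-(3-methoxy-4-(triisopropylsilyloxy)phenyl)ethyl]-4-(triisopropylsilyloxy)phenyl}methane, via 9-{2-[3-methoxy-4-(triisopropylsilyloxy)phenyl]ethyl}-9-borabicyclo[3.3.1]nonane 9 (not isolated)
Conditions: 8, 9-BBN dimer (1.35 equiv), THF, 0 °C → rt, 4 h; then 6, Pd(OAc)2 (10 mol%), SPhos (20 mol%), aq. 3 M K3PO4 (6 equiv), THF, 65 °C, 16 h
Reagents that add atoms: 9-borabicyclo[3.3.1]nonane, [H]B1C2CCCC1CCC2 (gives the boron bicycle of 9; only H stays in 10)
Why: Anti-Markovnikov hydroboration of the styrene followed by a two-fold B-alkyl Suzuki–Miyaura coupling, in which Pd/SPhos inserts into the electron-rich ortho-substituted aryl bromides and reductive elimination outruns β-hydride elimination.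

Step 6
Reactants: 10 bis{2-methoxy-6-[2-(3-methoxy-4-(triisopropylsilyloxy)phenyl)ethyl]-4-(triisopropylsilyloxy)phenyl}methane
Product: 11 4,4'-methylenebis{3-[2-(4-hydroxy-3-methoxyphenyl)ethyl]-5-methoxyphenol} (CNP0079383.0)
Conditions: TBAF (6 equiv), AcOH (6 equiv), THF, 0 °C → rt
Reagents that add atoms: none
Why: Fluoride-mediated cleavage of all four aryl silyl ethers (Si–F bond formation), buffered with AcOH so the electron-rich tetraphenol is never exposed to basic phenoxide conditions.

**Compound list**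
1 | 3-bromo-5-methoxyphenol | COc1cc(O)cc(Br)c1 | starting material
2 | (3-bromo-5-methoxyphenoxy)triisopropylsilane | COc1cc(O[Si](C(C)C)(C(C)C)C(C)C)cc(Br)c1 | intermediate
3 | [2-bromo-6-methoxy-4-(triisopropylsilyloxy)phenyl]lithium | COc1cc(O[Si](C(C)C)(C(C)C)C(C)C)cc(Br)c1[Li] | intermediate
4 | 2-bromo-6-methoxy-4-(triisopropylsilyloxy)benzaldehyde | COc1cc(O[Si](C(C)C)(C(C)C)C(C)C)cc(Br)c1C=O | intermediate
5 | bis[2-bromo-6-methoxy-4-(triisopropylsilyloxy)phenyl]methanol | COc1cc(O[Si](C(C)C)(C(C)C)C(C)C)cc(Br)c1C(O)c1c(Br)cc(O[Si](C(C)C)(C(C)C)C(C)C)cc1OC | intermediate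
6 | bis[2-bromo-6-methoxy-4-(triisopropylsilyloxy)phenyl]methane | COc1cc(O[Si](C(C)C)(C(C)C)C(C)C)cc(Br)c1Cc1c(Br)cc(O[Si](C(C)C)(C(C)C)C(C)C)cc1OC | intermediate
7 | 2-methoxy-4-vinylphenol (4-vinylguaiacol) | C=Cc1ccc(O)c(OC)c1 | starting material
8 | triisopropyl(2-methoxy-4-vinylphenoxy)silane | C=Cc1ccc(O[Si](C(C)C)(C(C)C)C(C)C)c(OC)c1 | intermediate
9 | 9-{2-[3-methoxy-4-(triisopropylsilyloxy)phenyl]ethyl}-9-borabicyclo[3.3.1]nonane | COc1cc(CCB2C3CCCC2CCC3)ccc1O[Si](C(C)C)(C(C)C)C(C)C | intermediate
10 | bis{2-methoxy-6-[2-(3-methoxy-4-(triisopropylsilyloxy)phenyl)ethyl]-4-(triisopropylsilyloxy)phenyl}methane | COc1cc(CCc2cc(O[Si](C(C)C)(C(C)C)C(C)C)cc(OC)c2Cc2c(CCc3ccc(O[Si](C(C)C)(C(C)C)C(C)C)c(OC)c3)cc(O[Si](C(C)C)(C(C)C)C(C)C)cc2OC)ccc1O[Si](C(C)C)(C(C)C)C(C)C | intermediate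
11 | 4,4'-methylenebis{3-[2-(4-hydroxy-3-methoxyphenyl)ethyl]-5-methoxyphenol} | COc1cc(CCc2cc(O)cc(OC)c2Cc2c(CCc3ccc(O)c(OC)c3)cc(O)cc2OC)ccc1O | target

**Totals**
Total step count: 6. Longest linear sequence: 5 (steps 1, 2, 3, 5, 6).

**Three steps most likely to fail**

Step 5 (double B-alkyl Suzuki, the key step). Two couplings must both succeed at bromides ortho to the bulky diarylmethyl group; stalling at mono-coupling or protodebromination are the likely failures. The fallback sets out from 6 and 8 and comes back at 10. A double Mizoroki–Heck reaction of 6 with styrene 8 (Pd2(dba)3, P(t-Bu)3, Cy2NMe, dioxane, 100 °C) gives bis{2-methoxy-6-[(E)-2-(3-methoxy-4-(triisopropylsilyloxy)phenyl)ethenyl]-4-(triisopropylsilyloxy)phenyl}methane F3. Hydrogenation of both stilbene C=C bonds (H2, Pd/C, EtOAc, rt) then gives 10.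

Step 2 (lithiation and one-pot double addition). The ortho-bromoaryllithium 3 may lose LiBr before the second, hindered addition to 4 is complete. The fallback sets out from 2 and comes back at 5. One portion of 2 is lithiated with LDA and quenched with DMF, and aldehyde 4 is isolated. A second portion of 2 is lithiated to 3 and transmetalated with MgBr2·OEt2 to [2-bromo-6-methoxy-4-(triisopropylsilyloxy)phenyl]magnesium bromide F1, which tolerates 0 °C. F1 is added to 4 (THF, −78 → 0 °C) to give 5.

Step 3 (ionic hydrogenation). Under TFA the very electron-rich carbinol could fragment by ipso-protonation or lose silyl groups. The fallback sets out from 5 and comes back at 10. Carbinol 5 is carried directly into the double B-alkyl Suzuki coupling with borane 9 (conditions of step 5; the free OH is tolerated) to give bis{2-methoxy-6-[2-(3-methoxy-4-(triisopropylsilyloxy)phenyl)ethyl]-4-(triisopropylsilyloxy)phenyl}methanol F2. Its benzhydrylic OH is then removed by hydrogenolysis (H2, Pd/C, EtOAc/AcOH, rt), which is safe once no aryl bromide remains, giving 10.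

**Further compounds**
F1 | step 2 | [2-bromo-6-methoxy-4-(triisopropylsilyloxy)phenyl]magnesium bromide | COc1cc(O[Si](C(C)C)(C(C)C)C(C)C)cc(Br)c1[Mg]Br
F2 | step 3 | bis{2-methoxy-6-[2-(3-methoxy-4-(triisopropylsilyloxy)phenyl)ethyl]-4-(triisopropylsilyloxy)phenyl}methanol | COc1cc(CCc2cc(O[Si](C(C)C)(C(C)C)C(C)C)cc(OC)c2C(O)c2c(CCc3ccc(O[Si](C(C)C)(C(C)C)C(C)C)c(OC)c3)cc(O[Si](C(C)C)(C(C)C)C(C)C)cc2OC)ccc1O[Si](C(C)C)(C(C)C)C(C)C
F3 | step 5 | bis{2-methoxy-6-[(E)-2-(3-methoxy-4-(triisopropylsilyloxy)phenyl)ethenyl]-4-(triisopropylsilyloxy)phenyl}methane | COc1cc(/C=C/c2cc(O[Si](C(C)C)(C(C)C)C(C)C)cc(OC)c2Cc2c(/C=C/c3ccc(O[Si](C(C)C)(C(C)C)C(C)C)c(OC)c3)cc(O[Si](C(C)C)(C(C)C)C(C)C)cc2OC)ccc1O[Si](C(C)C)(C(C)C)C(C)C
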